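## Retrosynthetic overview
1. C3–O acyl bond, made last: linoleoyl chloride + (3S,9R,10R)-9,10-epoxyheptadec-1-ene-4,6-diyn-3-ol.
2. C5–C6 sp–sp bond (Cadiot–Chodkiewicz): (S)-5-bromopent-1-en-4-yn-3-ol + (2R,3R)-2-heptyl-3-propargyloxirane.
3. The oxirane is the only ring. It is closed once, in step 5, by invertive attack of the C10 oxygen on a C9 mesylate. C11–C12 comes from n-hexylMgBr/Cu on a primary tosylate.
4. Key C8–C9 bond: allenylboration of (R)-glyceraldehyde acetonide through a closed six-membered, [3,3]-type transition state. C10 is bought and C9 is set anti to it.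
5. Bromo-enynol from D-erythronolactone acetonide (C3 bought): lactol, Wittig vinyl, chloride, double elimination to the alkyne (erases the second sugar centre), bromination.

Assumption: the SMILES is read literally, giving (3S) and a trans-(9R,10R)-oxirane; compound 1 is bought and distilled just before use.

## Route

Step 1
Reactants: 1 (R)-2,2-dimethyl-1,3-dioxolane-4-carbaldehyde; 2 allenylboronic acid pinacol ester
Product: 4 (S)-1-[(R)-2,2-dimethyl-1,3-dioxolan-4-yl]but-3-yn-1-ol, via pinacol borate ester 3 (not isolated)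
Conditions: 2 (1.3 equiv), (PhO)2P(O)OH (5 mol %), 4 Å MS, PhMe, 0 °C → rt, 24 h; aq. NaHCO3; chromatography (anti:syn expected ca. 4–5:1)
Reagents that add atoms: none
Why: In this allenylboration the aldehyde binds to boron and the O=C/B–C=C=C array reorganises in one concerted six-electron shift through a closed chair (formally a [3,3]-sigmatropic, bora-oxa-Cope type SE2′ process) that makes C8–C9 and turns the allene into the alkyne, while the bought C10 centre directs Felkin–Anh/Cornforth attack to give the anti (9S) carbinol.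

Step 2
Reactants: 4 (S)-1-[(R)-2,2-dimethyl-1,3-dioxolan-4-yl]but-3-yn-1-ol
Product: 5 (S)-1-[(R)-2,2-dimethyl-1,3-dioxolan-4-yl]but-3-yn-1-yl methanesulfonate
Conditions: MsCl, Et3N, CH2Cl2, 0 °C
Reagents that add atoms: methanesulfonyl chloride, CS(=O)(=O)Cl
Why: O-sulfonylation of the only free hydroxyl marks C9 as the future electrophilic carbon without touching a C–O bond, so both centres are retained.

Step 3
Reactants: 5 (S)-1-[(R)-2,2-dimethyl-1,3-dioxolan-4-yl]but-3-yn-1-yl methanesulfonate
Product: 6 (2R,3S)-1,2-dihydroxyhex-5-yn-3-yl methanesulfonate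
Conditions: AcOH–H2O 4:1, 40 °C
Reagents that add atoms: none
Why: Acid-catalysed acetal hydrolysis frees the C10/C11 diol, and the secondary mesylate and the alkyne are inert to weak aqueous acid.

Step 4
Reactants: 6 (2R,3S)-1,2-dihydroxyhex-5-yn-3-yl methanesulfonate
Product: 7 (2R,3S)-2-hydroxy-3-(methylsulfonyloxy)hex-5-yn-1-yl 4-methylbenzenesulfonate
Conditions: TsCl (1.05 equiv), pyridine, CH2Cl2, 0 °C
Reagents that add atoms: p-toluenesulfonyl chloride, Cc1ccc(cc1)S(=O)(=O)Cl
Why: Selective sulfonylation takes the primary hydroxyl because the secondary one is hindered and deactivated by the neighbouring mesylate, and pyridine is too weak a base to start ring closure.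

Step 5
Reactants: 7 (2R,3S)-2-hydroxy-3-(methylsulfonyloxy)hex-5-yn-1-yl 4-methylbenzenesulfonate; 8 n-hexylmagnesium bromide
Product: 10 (2R,3R)-2-heptyl-3-(prop-2-yn-1-yl)oxirane, via hydroxy mesylate 9 (not isolated)
Conditions: 8 (3.5 equiv), CuI (15 mol %), THF, −40 → −10 °C; MeOH quench, then K2CO3, MeOH, rt
Reagents that add atoms: none
Why: Copper-catalysed Grignard/sulfonate cross-coupling (Kochi–Schlosser type) replaces only the primary tosylate, and K2CO3 then drives a Williamson-type 3-exo-tet SN2 in which the retained C10 oxygen displaces the C9 mesylate with inversion (9S → 9R), so the anti hydroxy mesylate gives the trans-(9R,10R)-oxirane.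

Step 6
Reactants: 11 (−)-2,3-O-isopropylidene-D-erythronolactone
Product: 12 2,3-O-isopropylidene-D-erythrose (lactol, anomeric mixture)
Conditions: DIBAL-H (1.1 equiv), CH2Cl2, −78 °C; Rochelle salt
Reagents that add atoms: none
Why: Partial hydride reduction of a γ-lactone stops at the stable aluminium hemiacetal at −78 °C, and both bought centres are untouched.

Step 7
Reactants: 12 2,3-O-isopropylidene-D-erythrose
Product: 13 [(4R,5S)-2,2-dimethyl-5-vinyl-1,3-dioxolan-4-yl]methanol
Conditions: Ph3PCH3Br (2.5 equiv), KOtBu (2.4 equiv), THF, 0 °C → rt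
Reagents that add atoms: methyltriphenylphosphonium bromide, C[P+](c1ccccc1)(c1ccccc1)c1ccccc1.[Br-]
Why: Wittig methylenation captures the open hydroxy-aldehyde form of the lactol and installs C1=C2 next to the centre that becomes C3, with the cis-dioxolane holding that centre against epimerisation.

Step 8
Reactants: 13 [(4R,5S)-2,2-dimethyl-5-vinyl-1,3-dioxolan-4-yl]methanol
Product: 14 (4S,5S)-4-(chloromethyl)-2,2-dimethyl-5-vinyl-1,3-dioxolane
Conditions: PPh3, CCl4, reflux
Reagents that add atoms: carbon tetrachloride, ClC(Cl)(Cl)Cl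
Why: The Appel reaction converts the primary alcohol into the chloride under neutral conditions that spare acetonide and alkene, and the change of descriptor at C4 reflects CIP priorities only.

Step 9
Reactants: 14 (4S,5S)-4-(chloromethyl)-2,2-dimethyl-5-vinyl-1,3-dioxolane
Product: 16 (S)-pent-1-en-4-yn-3-ol, via chlorodienol lithium alkoxide 15 (not isolated)
Conditions: LDA (5 equiv), THF, −78 → −20 °C; aq. NH4Cl; careful concentration (volatile)
Reagents that add atoms: none
Why: In this base-induced double elimination, deprotonation α to chlorine expels the β-alkoxy oxygen (the dioxolane collapses and sheds acetone) and dehydrochlorination of the vinyl chloride gives the alkyne, so the second sugar centre is erased while the C3–O bond is never broken and C3 stays (S).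

Step 10
Reactants: 16 (S)-pent-1-en-4-yn-3-ol
Product: 17 (S)-5-bromopent-1-en-4-yn-3-ol
Conditions: NBS (1.1 equiv), AgNO3 (10 mol %), acetone, rt, dark
Reagents that add atoms: N-bromosuccinimide, O=C1CCC(=O)N1Br
Why: Silver-catalysed electrophilic bromination proceeds through the silver acetylide and is much faster than attack on the monosubstituted alkene, and the product is also less volatile than 16.

Step 11
Reactants: 10 (2R,3R)-2-heptyl-3-(prop-2-yn-1-yl)oxirane; 17 (S)-5-bromopent-1-en-4-yn-3-ol
Product: 18 (3S)-8-[(2R,3R)-3-heptyloxiran-2-yl]oct-1-ene-4,6-diyn-3-ol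
Conditions: CuCl (10 mol %), NH2OH·HCl (cat.), 30 % aq. n-BuNH2, Et2O, 0 °C, slow addition of 17 to 10
Reagents that add atoms: none
Why: Cadiot–Chodkiewicz coupling joins the copper acetylide of 10 to the bromoalkyne selectively as the unsymmetrical diyne, and the free alcohol and the 1,2-disubstituted epoxide tolerate the short exposure to cold aqueous amine.

Step 12
Reactants: 18 (3S)-8-[(2R,3R)-3-heptyloxiran-2-yl]oct-1-ene-4,6-diyn-3-ol; 19 linoleoyl chloride
Product: 20 (3S)-8-[(2R,3R)-3-heptyloxiran-2-yl]oct-1-ene-4,6-diyn-3-yl (9Z,12Z)-octadeca-9,12-dienoate (target)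
Conditions: 19 (1.2 equiv), Et3N, DMAP (10 mol %), CH2Cl2, 0 °C, Ar
Reagents that add atoms: none
Why: DMAP-catalysed O-acylation forms the ester at oxygen with retention at C3, and the buffered cold conditions leave the epoxide, the diyne and the skipped Z,Z-diene intact.

## Compound list
1 | (R)-2,2-dimethyl-1,3-dioxolane-4-carbaldehyde | O=C[C@H]1COC(C)(C)O1 | starting material
2 | allenylboronic acid pinacol ester | C=C=CB1OC(C)(C)C(C)(C)O1 | starting material
3 | (S)-1-[(R)-2,2-dimethyl-1,3-dioxolan-4-yl]but-3-yn-1-yl pinacol borate | C#CC[C@H](OB1OC(C)(C)C(C)(C)O1)[C@H]2COC(C)(C)O2 | intermediate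
4 | (S)-1-[(R)-2,2-dimethyl-1,3-dioxolan-4-yl]but-3-yn-1-ol | C#CC[C@H](O)[C@H]1COC(C)(C)O1 | intermediate
5 | (S)-1-[(R)-2,2-dimethyl-1,3-dioxolan-4-yl]but-3-yn-1-yl methanesulfonate | C#CC[C@H](OS(C)(=O)=O)[C@H]1COC(C)(C)O1 | intermediate
6 | (2R,3S)-1,2-dihydroxyhex-5-yn-3-yl methanesulfonate | C#CC[C@H](OS(C)(=O)=O)[C@H](O)CO | intermediate
7 | (2R,3S)-2-hydroxy-3-(methylsulfonyloxy)hex-5-yn-1-yl 4-methylbenzenesulfonate | C#CC[C@H](OS(C)(=O)=O)[C@H](O)COS(=O)(=O)c1ccc(C)cc1 | intermediate
8 | n-hexylmagnesium bromide | CCCCCC[Mg]Br | starting material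
9 | (4S,5R)-5-hydroxydodec-1-yn-4-yl methanesulfonate | C#CC[C@H](OS(C)(=O)=O)[C@H](O)CCCCCCC | intermediate
10 | (2R,3R)-2-heptyl-3-(prop-2-yn-1-yl)oxirane | C#CC[C@H]1O[C@@H]1CCCCCCC | intermediate
11 | (−)-2,3-O-isopropylidene-D-erythronolactone, (3aR,6aR) | O=C1OC[C@H]2OC(C)(C)O[C@@H]12 | starting material
12 | 2,3-O-isopropylidene-D-erythrose (lactol, anomeric mixture) | OC1OC[C@H]2OC(C)(C)O[C@@H]12 | intermediate
13 | [(4R,5S)-2,2-dimethyl-5-vinyl-1,3-dioxolan-4-yl]methanol | C=C[C@@H]1OC(C)(C)O[C@@H]1CO | intermediate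
14 | (4S,5S)-4-(chloromethyl)-2,2-dimethyl-5-vinyl-1,3-dioxolane | C=C[C@@H]1OC(C)(C)O[C@@H]1CCl | intermediate
15 | (3S)-5-chloropenta-1,4-dien-3-ol (present as lithium alkoxide, E/Z undefined) | C=C[C@H](O)C=CCl | intermediate
16 | (S)-pent-1-en-4-yn-3-ol | C=C[C@H](O)C#C | intermediate
17 | (S)-5-bromopent-1-en-4-yn-3-ol | C=C[C@H](O)C#CBr | intermediate
18 | (3S)-8-[(2R,3R)-3-heptyloxiran-2-yl]oct-1-ene-4,6-diyn-3-ol | C=C[C@H](O)C#CC#CC[C@H]1O[C@@H]1CCCCCCC | intermediate
19 | linoleoyl chloride, (9Z,12Z) | CCCCC/C=C\C/C=C\CCCCCCCC(=O)Cl | starting material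
20 | (3S)-8-[(2R,3R)-3-heptyloxiran-2-yl]oct-1-ene-4,6-diyn-3-yl (9Z,12Z)-octadeca-9,12-dienoate | C=C[C@@H](C#CC#CC[C@H]1O[C@@H]1CCCCCCC)OC(=O)CCCCCCC/C=C\C/C=C\CCCCC | target

## Step count and risks
Total step count: 12.
Longest linear sequence: 7 steps (1–5, 11, 12). The branch 6–10, 11, 12 is equally long.

**Step 1.** The pinacol reagent is sluggish and the single bought centre gives only moderate anti selectivity. The fallback buys C9 as well. It sets out at the position of 1: both 1 and 2 are replaced by commercial 2-deoxy-D-ribose F1. It comes back to the route at 4. Ohira–Bestmann homologation of the free lactol (dimethyl 1-diazo-2-oxopropylphosphonate, K2CO3, MeOH) gives (2R,3S)-hex-5-yne-1,2,3-triol F2. 2,2-Dimethoxypropane/PPTS then closes the favoured terminal dioxolane, because the internal one would be cis-disubstituted, and this product is 4.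

**Step 5.** The tosylate, mesylate, alkoxide and acidic alkyne C–H all face the organometallic at once. The fallback closes the ring before the chain is built. It sets out from 6 and comes back at 10.
- K2CO3/MeOH converts 6, by the same invertive closure, into [(2R,3R)-3-(prop-2-yn-1-yl)oxiran-2-yl]methanol F3.
- TsCl/Et3N/DMAP gives [(2R,3R)-3-(prop-2-yn-1-yl)oxiran-2-yl]methyl 4-methylbenzenesulfonate F4.
- (n-Hex)2CuLi (3 equiv, Et2O, −40 °C) displaces the primary sulfonate of the epoxy tosylate to give 10.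

**Step 9.** Deprotonation at the allylic C–H can compete with the desired one, and the product is very volatile. The fallback makes the alkyne by one-carbon homologation instead of elimination. It sets out from 1 and comes back at 16.
- Wittig methylenation of 1 gives (S)-2,2-dimethyl-4-vinyl-1,3-dioxolane F5.
- Aqueous acid gives (S)-but-3-ene-1,2-diol F6.
- TESCl/imidazole gives the bis(triethylsilyl) ether F7.
- Swern conditions oxidise the primary TES ether selectively to (S)-2-(triethylsilyloxy)but-3-enal F8.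
- The Ohira–Bestmann reagent at 0 °C gives (S)-triethyl(pent-1-en-4-yn-3-yloxy)silane F9.
- AcOH/THF/H2O releases 16.

The glyceraldehyde centre carries vinyl in place of CHO and ethynyl in place of CH2OH, which is again (S).

Further compounds
F1 | step 1 | 2-deoxy-D-ribose (aldehydo form drawn) | O=CC[C@H](O)[C@H](O)CO
F2 | step 1 | (2R,3S)-hex-5-yne-1,2,3-triol | C#CC[C@H](O)[C@H](O)CO
F3 | step 5 | [(2R,3R)-3-(prop-2-yn-1-yl)oxiran-2-yl]methanol | C#CC[C@H]1O[C@@H]1CO
F4 | step 5 | [(2R,3R)-3-(prop-2-yn-1-yl)oxiran-2-yl]methyl 4-methylbenzenesulfonate | C#CC[C@H]1O[C@@H]1COS(=O)(=O)c2ccc(C)cc2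
F5 | step 9 | (S)-2,2-dimethyl-4-vinyl-1,3-dioxolane | C=C[C@H]1COC(C)(C)O1
F6 | step 9 | (S)-but-3-ene-1,2-diol | C=C[C@H](O)CO
F7 | step 9 | (S)-but-3-ene-1,2-diol bis(triethylsilyl) ether | C=C[C@H](O[Si](CC)(CC)CC)CO[Si](CC)(CC)CC
F8 | step 9 | (S)-2-(triethylsilyloxy)but-3-enal | C=C[C@H](O[Si](CC)(CC)CC)C=O
F9 | step 9 | (S)-triethyl(pent-1-en-4-yn-3-yloxy)silane | C=C[C@H](O[Si](CC)(CC)CC)C#C
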